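**Retrosynthetic overview**

- Feature: the 1,4-disubstituted benzene ring, in which C1 carries the hydroxyl and C4 the CH2CH2O-docosanoyl chain. C1 is read as the carbonyl carbon of a four-carbon enone and C4 as the α-carbon of an aldehyde, so the arene is built and not bought.
- The ester C–O bond is made first: docosanoic acid 1, as its chloride 2, with butane-1,4-diol 3 leads to hydroxy ester 4 and, after oxidation, to aldehyde 5.
- The ring is disconnected at C4–C5 (Michael addition) and C2=C3 (aldol condensation): 5 and methyl vinyl ketone 6 give, through keto-aldehyde 7 and ketol 8, cyclohexenone 9. This six-membered carbocycle is the only ring formed.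
- Dehydrogenation of 9 through dienone 10 gives the phenol 11 (target) with the hydroxyl free and para to the chain; no protecting group is used.

Key step: step 4

Assumption: the target has no stereogenic element, so the structure given is met without stereocontrol; the single stereocentre that appears on the way (ring CH of 7 to 9) is carried as the racemate and disappears in step 5.

**Route**

Step 1
Reactants: 1 docosanoic acid
Product: 2 docosanoyl chloride
Conditions: (COCl)2 (1.5 equiv), DMF (cat.), CH2Cl2, rt → 40 °C; evaporate, use crude
Reagents that add atoms: oxalyl chloride, O=C(Cl)C(=O)Cl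
Why: Acyl chloride formation through the DMF-derived chloroiminium (Vilsmeier-type) catalyst; the saturated acid has no other reactive site and the gaseous co-products leave the flask.

Step 2
Reactants: 2 docosanoyl chloride; 3 butane-1,4-diol
Product: 4 4-hydroxybutyl docosanoate
Conditions: 3 (8 equiv), pyridine (1.5 equiv), THF, 0 °C → rt, slow addition of 2; aqueous wash
Reagents that add atoms: none
Why: Nucleophilic acyl substitution (acylation of an alcohol by an acid chloride) in which the large excess of diol in homogeneous solution should make the monoester the statistically dominant product, the unreacted diol being washed out with water.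

Step 3
Reactants: 4 4-hydroxybutyl docosanoate
Product: 5 4-oxobutyl docosanoate
Conditions: TEMPO (10 mol%), PhI(OAc)2 (1.1 equiv), CH2Cl2, rt
Reagents that add atoms: none
Why: Nitroxyl-catalysed (TEMPO/oxoammonium) oxidation of a primary alcohol, which should stop at the aldehyde in the absence of water and leave the ester untouched.

Step 4
Reactants: 5 4-oxobutyl docosanoate; 6 methyl vinyl ketone (but-3-en-2-one)
Product: 9 racemic 2-(4-oxocyclohex-2-en-1-yl)ethyl docosanoate, via keto-aldehyde 7 (not isolated), via ketol 8 (not isolated)
Conditions: 6 (1.5 equiv), Et2NH (0.3 equiv), THF, 0 °C → rt; evaporate volatiles; then TsOH·H2O (0.2 equiv), toluene, reflux (Dean–Stark)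
Reagents that add atoms: none
Why: Diethylamine condenses with 5 to an enamine whose α-carbon adds to the β-carbon of 6 (enamine Michael addition, ring bond C4–C5 of the future phenol), and hydrolysis by the water released in the condensation returns the amine and gives 7. After removal of the volatiles, acid turns the methyl ketone of 7 into its enol, which attacks the aldehyde carbon in a 6-(enolendo)-exo-trig aldol closure to 8, and loss of water gives the conjugated enone 9 (ring bond C2=C3). The closest known reaction type is the amine-catalysed Michael addition of aldehydes to vinyl ketones followed by Robinson-type aldol condensation to 4-substituted cyclohex-2-enones. The one new stereocentre (the ring CH bearing the chain) is not controlled and should form as the racemate, which is acceptable because step 5 makes this carbon sp2. The selectivity needed is mono-addition and a single mode of ring closure: 5 has only one enolisable position, the α-branched adduct 7 should form an enamine far more slowly than 5 so that a second addition is held back with a small excess of 6, and closure through the internal CH2 of the ketone or through the aldehyde α-carbon would give four-membered rings. The ester is remote from every reacting centre and should not be attacked by a catalytic secondary amine at room temperature or by TsOH in dry toluene.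

Step 5
Reactants: 9 racemic 2-(4-oxocyclohex-2-en-1-yl)ethyl docosanoate
Product: 11 2-(4-hydroxyphenyl)ethyl docosanoate, via dienone 10 (not isolated)
Conditions: Pd(TFA)2 (5 mol%), 2-(dimethylamino)pyridine (10 mol%), TsOH·H2O (20 mol%), O2 (1 atm), DMSO, 80 °C
Reagents that add atoms: none
Why: Aerobic palladium(II)-catalysed dehydrogenation, in which a palladium enolate at the α′ carbon undergoes β-hydride elimination to dienone 10, which enolises to the phenol while O2 reoxidises Pd(0); the ring stereocentre disappears and the ester is inert.

**Compound list**

1 | docosanoic acid | CCCCCCCCCCCCCCCCCCCCCC(=O)O | starting material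
2 | docosanoyl chloride | CCCCCCCCCCCCCCCCCCCCCC(=O)Cl | intermediate
3 | butane-1,4-diol | OCCCCO | starting material
4 | 4-hydroxybutyl docosanoate | CCCCCCCCCCCCCCCCCCCCCC(=O)OCCCCO | intermediate
5 | 4-oxobutyl docosanoate | CCCCCCCCCCCCCCCCCCCCCC(=O)OCCCC=O | intermediate
6 | methyl vinyl ketone (but-3-en-2-one) | CC(=O)C=C | starting material
7 | 3-formyl-6-oxoheptyl docosanoate (keto-aldehyde, racemic) | CCCCCCCCCCCCCCCCCCCCCC(=O)OCCC(C=O)CCC(C)=O | intermediate
8 | 2-(2-hydroxy-4-oxocyclohexyl)ethyl docosanoate (ketol, racemic mixture of diastereomers) | CCCCCCCCCCCCCCCCCCCCCC(=O)OCCC1CCC(=O)CC1O | intermediate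
9 | 2-(4-oxocyclohex-2-en-1-yl)ethyl docosanoate (racemic) | CCCCCCCCCCCCCCCCCCCCCC(=O)OCCC1CCC(=O)C=C1 | intermediate
10 | 2-(4-oxocyclohexa-2,5-dien-1-yl)ethyl docosanoate (dienone, keto tautomer of 11) | CCCCCCCCCCCCCCCCCCCCCC(=O)OCCC1C=CC(=O)C=C1 | intermediate
11 | 2-(4-hydroxyphenyl)ethyl docosanoate (achiral) | CCCCCCCCCCCCCCCCCCCCCC(=O)OCCc1ccc(O)cc1 | target

**Count**

Total steps: 5. Longest linear sequence: 5 steps (1 → 2 → 4 → 5 → 9 → 11).

**Steps most likely to fail**

1. Step 4. The enamine of 5 may add to free 5 (self-aldol condensation), the adduct 7 may take up a second molecule of enone, and 6 may oligomerise under the amine, so that material is diverted before the ring closes. The fallback sets out from 5 and comes back to the route at 9. It replaces catalytic turnover by stoichiometric pre-activation. Compound 5 is condensed with piperidine (1.1 equiv, 4 Å molecular sieves, toluene, rt) to the enamine (E)-4-(piperidin-1-yl)but-3-en-1-yl docosanoate F1, so that no free aldehyde remains. F1 then takes up one molecule of 6 in a Stork enamine reaction of the cycloaddition type, giving the aminal 2-[6-methyl-2-(piperidin-1-yl)-3,4-dihydro-2H-pyran-3-yl]ethyl docosanoate F2, which cannot add a second enone. Warming F2 in AcOH/NaOAc/H2O/THF should open it to 7 with loss of piperidine, and the same buffer should close 7 to 9.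

2. Step 5. The dehydrogenation may stall at partial conversion because the palladium aggregates to inactive metal, a risk raised by the poor solubility of the waxy ester in DMSO. The fallback sets out from 9 and comes back at 11. It replaces the catalytic dehydrogenation by a halogenation–elimination sequence in which no phenol is present while the halogen is introduced. α′-Bromination of 9 with phenyltrimethylammonium tribromide (THF, 0 °C) should give 2-(5-bromo-4-oxocyclohex-2-en-1-yl)ethyl docosanoate F3. Heating F3 with Li2CO3 and LiBr in DMF (100 °C) should remove hydrogen bromide to give dienone 10, which enolises to 11.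

3. Step 2. A second acylation of the monoester may compete with the first if the diol is not fully dissolved or the chloride is added quickly, and separation of the waxy mono- and diesters may be laborious. The fallback sets out from 2 and comes back at 5, bypassing 4 and step 3. It uses a monofunctional alcohol with a masked aldehyde instead of statistical differentiation of a diol. Acylation of commercial pent-4-en-1-ol with 2 (pyridine, CH2Cl2, 0 °C → rt) should give pent-4-en-1-yl docosanoate F4. Ozonolysis of F4 (O3, CH2Cl2, −78 °C; then PPh3) should cleave the terminal alkene to aldehyde 5 with loss of formaldehyde.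

**Further compounds**

F1 | step 4 | (E)-4-(piperidin-1-yl)but-3-en-1-yl docosanoate | CCCCCCCCCCCCCCCCCCCCCC(=O)OCC/C=C/N1CCCCC1
F2 | step 4 | 2-[6-methyl-2-(piperidin-1-yl)-3,4-dihydro-2H-pyran-3-yl]ethyl docosanoate (racemic mixture of diastereomers) | CCCCCCCCCCCCCCCCCCCCCC(=O)OCCC1CC=C(C)OC1N2CCCCC2
F3 | step 5 | 2-(5-bromo-4-oxocyclohex-2-en-1-yl)ethyl docosanoate (racemic mixture of diastereomers) | CCCCCCCCCCCCCCCCCCCCCC(=O)OCCC1CC(Br)C(=O)C=C1
F4 | step 2 | pent-4-en-1-yl docosanoate | CCCCCCCCCCCCCCCCCCCCCC(=O)OCCCC=C
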